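**Plan**

- Retrosynthesis: the C8–CH2 bond of the prenyl group is cut back to an O5 prenyl ether (para-Claisen–Cope). The C6–CH2 bond of the hydroxylated chain is cut back to an O5 allyl ether (Claisen), the chain then being grown from the allyl group. The pyranone is cut at O1–C8a, C4–C4a and O1–C2.
- Enabling feature: in ring A, C8a carries O1 and the adjacent C4a carries the C4 carbonyl, and the C5 oxygen sits on the other side of C4a. Ring A therefore corresponds to a 3,5-dioxygenated benzyne whose flanking alkoxy group decides where the oxygen and the acyl carbon land.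
- Forward order: ring A is made as an o-silylaryl triflate and ring B as a 2-aryl-3-methoxyacrylic acid. Their union closes ring C (the pyranone) in one operation. Protecting-group exchange, the C6 chain, the C8 prenyl group and deprotection follow.
- Stereochemistry: the single stereocentre (R carbinol) comes from a Sharpless asymmetric epoxidation with D-(−)-diethyl tartrate. The C–O bond made there is not broken afterwards.

Key step: step 6

Assumption: isoflavone numbering (O1, C2, C3, C4, C4a, C5 to C8, C8a; ring B primed) is used for all chromen-4-ones, and the target SMILES is read as the R carbinol.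

**Route**

Step 1
Reactants: 1 3,5-dimethoxyphenol
Product: 2 2-bromo-3,5-dimethoxyphenol
Conditions: NBS, CH2Cl2, −78 °C → rt
Reagents that add atoms: N-bromosuccinimide, O=C1CCC(=O)N1Br
Why: Electrophilic bromination of the phenol at low temperature should go ortho to the hydroxyl group (para to a methoxy group), the less hindered activated position, and any 4-bromo isomer is removed by chromatography.

Step 2
Reactants: 2 2-bromo-3,5-dimethoxyphenol
Product: 5 3,5-dimethoxy-2-(trimethylsilyl)phenyl trifluoromethanesulfonate, via aryl trimethylsilyl ether 3 (not isolated), via lithium 2-silylphenoxide 4 (not isolated)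
Conditions: HMDS, THF, 65 °C, then evaporate; n-BuLi, THF, −100 → −78 °C; Tf2O, −100 °C → rt
Reagents that add atoms: hexamethyldisilazane, C[Si](C)(C)N[Si](C)(C)C; trifluoromethanesulfonic anhydride, O=S(=O)(OS(=O)(=O)C(F)(F)F)C(F)(F)F
Why: O-silylation, bromine–lithium exchange and a 1,3-shift of silicon from oxygen to carbon (retro-Brook rearrangement) put the silyl group ortho to the phenoxide, which the anhydride then traps, the standard entry to o-silylaryl triflates.

Step 3
Reactants: 6 2,4-dimethoxyphenylacetic acid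
Product: 7 methyl 2,4-dimethoxyphenylacetate
Conditions: MeOH, H2SO4 (cat.), reflux
Reagents that add atoms: methanol, CO
Why: Fischer esterification of an unhindered arylacetic acid.

Step 4
Reactants: 7 methyl 2,4-dimethoxyphenylacetate; 8 methyl formate
Product: 10 methyl (E)-2-(2,4-dimethoxyphenyl)-3-methoxyacrylate, via sodium formyl-ester enolate 9 (not isolated)
Conditions: NaH, HCO2Me, DMF, 0 °C → rt; then Me2SO4, 0 °C → rt
Reagents that add atoms: dimethyl sulfate, COS(=O)(=O)OC
Why: Crossed Claisen condensation with methyl formate gives the formyl ester as its sodium enolate, and O-methylation in DMF gives the (E)-β-methoxyacrylate, the established route to this acrylate class; the enol ether geometry is lost later in the ring closure and so is not critical.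

Step 5
Reactants: 10 methyl (E)-2-(2,4-dimethoxyphenyl)-3-methoxyacrylate
Product: 11 (E)-2-(2,4-dimethoxyphenyl)-3-methoxyacrylic acid
Conditions: LiOH, THF–MeOH–H2O, 40 °C; then 1 M HCl to pH 3, 0 °C
Reagents that add atoms: lithium hydroxide, [Li+].[OH-]
Why: Saponification of a β-alkoxyacrylate ester to the acid is a known conversion, and cold, mild acidification keeps the enol ether from hydrolysing.

Step 6
Reactants: 5 3,5-dimethoxy-2-(trimethylsilyl)phenyl trifluoromethanesulfonate; 11 (E)-2-(2,4-dimethoxyphenyl)-3-methoxyacrylic acid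
Product: 14 5,7,2',4'-tetramethoxyisoflavone, via 3,5-dimethoxybenzyne 12 (not isolated), via caesium 2-acylphenoxide 13 (not isolated)
Conditions: CsF (4 equiv), 5 (1.5 equiv), THF, 125 °C, sealed tube
Reagents that add atoms: none
Why: Proposed new method: fluoride removes the silyl group of 5 and triflate leaves to give aryne 12; the caesium carboxylate of 11 adds through oxygen at the aryne carbon remote from the flanking methoxy group (O1–C8a), the aryl anion formed next to that methoxy group attacks the ester carbonyl (C4–C4a), and the four-membered intermediate opens to the 2-acylphenoxide 13, which adds to the β-methoxy enone carbon and expels methoxide (O1–C2). The closest known reaction type is the fluoride-induced insertion of arynes into the C–O bond of carboxylic acids to give o-hydroxyaryl ketones, including the variant in which acrylic acids go on to chroman-4-ones by oxa-Michael closure, together with the aryne–salicylate xanthone annulation. The pyranone closes by 6-endo-trig addition of the phenoxide oxygen to C2 followed by elimination, an addition–elimination at a vinylogous ester. No stereocentre is formed. The step needs aryne regioselectivity, which the inductively withdrawing methoxy group beside the triple bond (the future C5 oxygen) should secure by directing the nucleophile to the distal carbon, and it needs O- rather than C-arylation, which is secured because a carboxylate can react only at oxygen; aprotic THF at high temperature favours acyl transfer over protonation to the aryl ester.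

Step 7
Reactants: 14 5,7,2',4'-tetramethoxyisoflavone
Product: 15 5,7,2',4'-tetrahydroxyisoflavone (2'-hydroxygenistein)
Conditions: BBr3 (8 equiv), CH2Cl2, −78 °C → rt
Reagents that add atoms: none
Why: Exhaustive Lewis-acid cleavage of aryl methyl ethers, a standard conversion of polymethoxyisoflavones into the polyphenols, done before any alkene or acid-sensitive group is present.

Step 8
Reactants: 15 5,7,2',4'-tetrahydroxyisoflavone
Product: 16 5-hydroxy-7,2',4'-tris(methoxymethoxy)isoflavone
Conditions: MOMCl (3.3 equiv), i-Pr2NEt, CH2Cl2–DMF, 0 °C → rt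
Reagents that add atoms: chloromethyl methyl ether, COCCl
Why: Base-mediated O-alkylation takes the three unchelated phenols, while the 5-OH, held in a hydrogen bond to the C4 carbonyl, stays free, the usual selectivity of 5-hydroxyisoflavones.

Step 9
Reactants: 16 5-hydroxy-7,2',4'-tris(methoxymethoxy)isoflavone; 17 allyl bromide
Product: 18 5-allyloxy-7,2',4'-tris(methoxymethoxy)isoflavone
Conditions: K2CO3, DMF, 60 °C
Reagents that add atoms: none
Why: Williamson etherification of the chelated 5-OH, now the only free phenol, under somewhat forcing conditions.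

Step 10
Reactants: 18 5-allyloxy-7,2',4'-tris(methoxymethoxy)isoflavone
Product: 20 6-allyl-5-hydroxy-7,2',4'-tris(methoxymethoxy)isoflavone, via C6 allyl dienone 19 (not isolated)
Conditions: PhNEt2, 200 °C
Reagents that add atoms: none
Why: Aromatic Claisen rearrangement, in which the [3,3] shift can reach only C6, the one free ortho position of O5, and tautomerisation of the dienone restores the chelated 5-OH.

Step 11
Reactants: 20 6-allyl-5-hydroxy-7,2',4'-tris(methoxymethoxy)isoflavone
Product: 21 6-allyl-5-(tert-butyldimethylsilyloxy)-7,2',4'-tris(methoxymethoxy)isoflavone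
Conditions: TBSOTf, 2,6-lutidine, CH2Cl2, −40 → 0 °C
Reagents that add atoms: tert-butyldimethylsilyl trifluoromethanesulfonate, CC(C)(C)[Si](C)(C)OS(=O)(=O)C(F)(F)F
Why: Silylation of a hindered, hydrogen-bonded phenol with a silyl triflate and a hindered base, which MOM ethers tolerate at low temperature; masking O5 keeps this phenol from binding titanium or opening the epoxide in steps 14 and 15.

Step 12
Reactants: 21 6-allyl-5-(tert-butyldimethylsilyloxy)-7,2',4'-tris(methoxymethoxy)isoflavone; 22 methacrolein
Product: 23 (E)-4-[5-(tert-butyldimethylsilyloxy)-7,2',4'-tris(methoxymethoxy)isoflavon-6-yl]-2-methylbut-2-enal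
Conditions: second-generation Hoveyda–Grubbs catalyst (H2IMes)Cl2Ru=CH(C6H4-2-OiPr) (5 mol%), methacrolein (10 equiv), CH2Cl2, 40 °C
Reagents that add atoms: none
Why: Olefin cross-metathesis of a terminal alkene with excess methacrolein, a pairing known to give the trisubstituted (E)-enal selectively; the E geometry matters because it fixes which epoxide configuration arises at the future carbinol carbon.

Step 13
Reactants: 23 (E)-4-[5-(tert-butyldimethylsilyloxy)-7,2',4'-tris(methoxymethoxy)isoflavon-6-yl]-2-methylbut-2-enal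
Product: 24 (E)-4-[5-(tert-butyldimethylsilyloxy)-7,2',4'-tris(methoxymethoxy)isoflavon-6-yl]-2-methylbut-2-en-1-ol
Conditions: NaBH4, CeCl3·7H2O, MeOH–THF, −40 °C
Reagents that add atoms: none
Why: Luche reduction, in which the enal is reduced 1,2-selectively at low temperature while the vinylogous ester carbonyl of the chromenone is left alone.

Step 14
Reactants: 24 (E)-4-[5-(tert-butyldimethylsilyloxy)-7,2',4'-tris(methoxymethoxy)isoflavon-6-yl]-2-methylbut-2-en-1-ol
Product: 25 [(2R,3R)-2-methyl-3-{[5-(tert-butyldimethylsilyloxy)-7,2',4'-tris(methoxymethoxy)isoflavon-6-yl]methyl}oxiran-2-yl]methanol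
Conditions: Ti(OiPr)4 (20 mol%), D-(−)-diethyl tartrate (24 mol%), t-BuOOH, 4 Å molecular sieves, CH2Cl2, −20 °C
Reagents that add atoms: tert-butyl hydroperoxide, CC(C)(C)OO
Why: Sharpless asymmetric epoxidation of an (E)-2-methyl allylic alcohol, a substrate class expected to react with high enantioselectivity; D-(−)-diethyl tartrate is the mirror image of the tartrate that turns (E)-allylic alcohols into (2S,3S)-epoxy alcohols, so it should deliver the (2R,3R) epoxide, whose C3–O bond becomes the R carbinol.

Step 15
Reactants: 25 [(2R,3R)-2-methyl-3-{[5-(tert-butyldimethylsilyloxy)-7,2',4'-tris(methoxymethoxy)isoflavon-6-yl]methyl}oxiran-2-yl]methanol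
Product: 27 5-(tert-butyldimethylsilyloxy)-6-[(2R)-2-hydroxy-3-methylbut-3-en-1-yl]-7,2',4'-tris(methoxymethoxy)isoflavone, via epoxy iodide 26 (not isolated)
Conditions: I2, PPh3, imidazole, THF, 0 °C; then Zn dust, AcOH, EtOH, 0 °C → rt
Reagents that add atoms: none
Why: Appel-type iodination of the primary alcohol followed by zinc insertion and β-elimination with opening of the epoxide (the reductive transposition of epoxy iodides to allylic alcohols); the C3–O bond is not touched, so the configuration from step 14 is carried over as R.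

Step 16
Reactants: 27 5-(tert-butyldimethylsilyloxy)-6-[(2R)-2-hydroxy-3-methylbut-3-en-1-yl]-7,2',4'-tris(methoxymethoxy)isoflavone; 28 prenyl bromide (1-bromo-3-methylbut-2-ene)
Product: 30 6-[(2R)-2-hydroxy-3-methylbut-3-en-1-yl]-7,2',4'-tris(methoxymethoxy)-5-(3-methylbut-2-en-1-yloxy)isoflavone, via caesium 5-phenoxide 29 (not isolated)
Conditions: CsF, DMF, rt
Reagents that add atoms: none
Why: Fluoride cleaves the aryl silyl ether and the phenoxide is alkylated in the same flask (one-pot desilylation–alkylation of aryl silyl ethers), while the secondary alcohol is not deprotonated by fluoride and stays free.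

Step 17
Reactants: 30 6-[(2R)-2-hydroxy-3-methylbut-3-en-1-yl]-7,2',4'-tris(methoxymethoxy)-5-(3-methylbut-2-en-1-yloxy)isoflavone
Product: 32 5-hydroxy-6-[(2R)-2-hydroxy-3-methylbut-3-en-1-yl]-7,2',4'-tris(methoxymethoxy)-8-(3-methylbut-2-en-1-yl)isoflavone, via C6 dienone 31 (not isolated)
Conditions: Eu(fod)3 (10 mol%), ClCH2CH2Cl, 80 °C
Reagents that add atoms: none
Why: Para-Claisen (Claisen–Cope) rearrangement under Eu(fod)3 catalysis: the [3,3] shift to the blocked C6 gives a dienone that cannot tautomerise, a Cope [3,3] shift relays the group to C8 as a linear prenyl unit, and enolisation restores the 5-OH; the carbinol centre is a spectator.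

Step 18
Reactants: 32 5-hydroxy-6-[(2R)-2-hydroxy-3-methylbut-3-en-1-yl]-7,2',4'-tris(methoxymethoxy)-8-(3-methylbut-2-en-1-yl)isoflavone
Product: 33 3-(2,4-dihydroxyphenyl)-5,7-dihydroxy-6-[(2R)-2-hydroxy-3-methylbut-3-en-1-yl]-8-(3-methylbut-2-en-1-yl)-4H-chromen-4-one (CNP0408283.2)
Conditions: HCl (2 M) in MeOH, 0 °C → rt
Reagents that add atoms: none
Why: Acid-catalysed acetal exchange removes the three MOM ethers; dilute acid at or below room temperature is chosen so that the prenyl group and the allylic carbinol (no C–O bond broken, configuration retained) are not drawn into cyclisation onto the neighbouring phenols.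

**Compound list**

1 | 3,5-dimethoxyphenol | COc1cc(O)cc(OC)c1 | starting material
2 | 2-bromo-3,5-dimethoxyphenol | COc1cc(O)c(Br)c(OC)c1 | intermediate
3 | (2-bromo-3,5-dimethoxyphenoxy)trimethylsilane | COc1cc(O[Si](C)(C)C)c(Br)c(OC)c1 | intermediate
4 | lithium 3,5-dimethoxy-2-(trimethylsilyl)phenoxide | COc1cc([O-])c([Si](C)(C)C)c(OC)c1.[Li+] | intermediate
5 | 3,5-dimethoxy-2-(trimethylsilyl)phenyl trifluoromethanesulfonate | COc1cc(OC)c([Si](C)(C)C)c(OS(=O)(=O)C(F)(F)F)c1 | intermediate
6 | 2,4-dimethoxyphenylacetic acid | O=C(O)Cc1ccc(OC)cc1OC | starting material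
7 | methyl 2,4-dimethoxyphenylacetate | COC(=O)Cc1ccc(OC)cc1OC | intermediate
8 | methyl formate | COC=O | starting material
9 | sodium 2-(2,4-dimethoxyphenyl)-3-methoxy-3-oxoprop-1-en-1-olate | COC(=O)C(=C[O-])c1ccc(OC)cc1OC.[Na+] | intermediate
10 | methyl (E)-2-(2,4-dimethoxyphenyl)-3-methoxyacrylate | CO/C=C(/C(=O)OC)c1ccc(OC)cc1OC | intermediate
11 | (E)-2-(2,4-dimethoxyphenyl)-3-methoxyacrylic acid | CO/C=C(/C(=O)O)c1ccc(OC)cc1OC | intermediate
12 | 3,5-dimethoxybenzyne | COC1=CC(OC)=CC#C1 | intermediate
13 | caesium 2-[(E)-2-(2,4-dimethoxyphenyl)-3-methoxyacryloyl]-3,5-dimethoxyphenoxide | CO/C=C(/C(=O)c1c([O-])cc(OC)cc1OC)c1ccc(OC)cc1OC.[Cs+] | intermediate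
14 | 5,7,2',4'-tetramethoxyisoflavone | COc1ccc(-c2coc3cc(OC)cc(OC)c3c2=O)c(OC)c1 | intermediate
15 | 5,7,2',4'-tetrahydroxyisoflavone (2'-hydroxygenistein) | O=c1c(-c2ccc(O)cc2O)coc2cc(O)cc(O)c12 | intermediate
16 | 5-hydroxy-7,2',4'-tris(methoxymethoxy)isoflavone | COCOc1ccc(-c2coc3cc(OCOC)cc(O)c3c2=O)c(OCOC)c1 | intermediate
17 | allyl bromide | C=CCBr | starting material
18 | 5-allyloxy-7,2',4'-tris(methoxymethoxy)isoflavone | COCOc1ccc(-c2coc3cc(OCOC)cc(OCC=C)c3c2=O)c(OCOC)c1 | intermediate
19 | 6-allyl-3-[2,4-bis(methoxymethoxy)phenyl]-7-(methoxymethoxy)-4H-chromene-4,5(6H)-dione (C6 allyl dienone) | C=CCC1C(=O)C2=C(C=C1OCOC)OC=C(c1ccc(OCOC)cc1OCOC)C2=O | intermediate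
20 | 6-allyl-5-hydroxy-7,2',4'-tris(methoxymethoxy)isoflavone | COCOc1ccc(-c2coc3cc(OCOC)c(CC=C)c(O)c3c2=O)c(OCOC)c1 | intermediate
21 | 6-allyl-5-(tert-butyldimethylsilyloxy)-7,2',4'-tris(methoxymethoxy)isoflavone | COCOc1ccc(-c2coc3cc(OCOC)c(CC=C)c(O[Si](C)(C)C(C)(C)C)c3c2=O)c(OCOC)c1 | intermediate
22 | methacrolein | C=C(C)C=O | starting material
23 | (E)-4-[5-(tert-butyldimethylsilyloxy)-7,2',4'-tris(methoxymethoxy)isoflavon-6-yl]-2-methylbut-2-enal | COCOc1ccc(-c2coc3cc(OCOC)c(C/C=C(\C)C=O)c(O[Si](C)(C)C(C)(C)C)c3c2=O)c(OCOC)c1 | intermediate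
24 | (E)-4-[5-(tert-butyldimethylsilyloxy)-7,2',4'-tris(methoxymethoxy)isoflavon-6-yl]-2-methylbut-2-en-1-ol | COCOc1ccc(-c2coc3cc(OCOC)c(C/C=C(\C)CO)c(O[Si](C)(C)C(C)(C)C)c3c2=O)c(OCOC)c1 | intermediate
25 | [(2R,3R)-2-methyl-3-{[5-(tert-butyldimethylsilyloxy)-7,2',4'-tris(methoxymethoxy)isoflavon-6-yl]methyl}oxiran-2-yl]methanol | COCOc1ccc(-c2coc3cc(OCOC)c(C[C@H]4O[C@]4(C)CO)c(O[Si](C)(C)C(C)(C)C)c3c2=O)c(OCOC)c1 | intermediate
26 | 5-(tert-butyldimethylsilyloxy)-6-{[(2R,3S)-3-(iodomethyl)-3-methyloxiran-2-yl]methyl}-7,2',4'-tris(methoxymethoxy)isoflavone | COCOc1ccc(-c2coc3cc(OCOC)c(C[C@H]4O[C@]4(C)CI)c(O[Si](C)(C)C(C)(C)C)c3c2=O)c(OCOC)c1 | intermediate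
27 | 5-(tert-butyldimethylsilyloxy)-6-[(2R)-2-hydroxy-3-methylbut-3-en-1-yl]-7,2',4'-tris(methoxymethoxy)isoflavone | COCOc1ccc(-c2coc3cc(OCOC)c(C[C@@H](O)C(C)=C)c(O[Si](C)(C)C(C)(C)C)c3c2=O)c(OCOC)c1 | intermediate
28 | prenyl bromide (1-bromo-3-methylbut-2-ene) | CC(C)=CCBr | starting material
29 | caesium 6-[(2R)-2-hydroxy-3-methylbut-3-en-1-yl]-7,2',4'-tris(methoxymethoxy)isoflavon-5-olate | COCOc1ccc(-c2coc3cc(OCOC)c(C[C@@H](O)C(C)=C)c([O-])c3c2=O)c(OCOC)c1.[Cs+] | intermediate
30 | 6-[(2R)-2-hydroxy-3-methylbut-3-en-1-yl]-7,2',4'-tris(methoxymethoxy)-5-(3-methylbut-2-en-1-yloxy)isoflavone | COCOc1ccc(-c2coc3cc(OCOC)c(C[C@@H](O)C(C)=C)c(OCC=C(C)C)c3c2=O)c(OCOC)c1 | intermediate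
31 | 3-[2,4-bis(methoxymethoxy)phenyl]-6-[(2R)-2-hydroxy-3-methylbut-3-en-1-yl]-7-(methoxymethoxy)-6-(2-methylbut-3-en-2-yl)-4H-chromene-4,5(6H)-dione (C6 dienone, both C6 epimers) | C=CC(C)(C)C1(C[C@@H](O)C(C)=C)C(=O)C2=C(C=C1OCOC)OC=C(c1ccc(OCOC)cc1OCOC)C2=O | intermediate
32 | 5-hydroxy-6-[(2R)-2-hydroxy-3-methylbut-3-en-1-yl]-7,2',4'-tris(methoxymethoxy)-8-(3-methylbut-2-en-1-yl)isoflavone | COCOc1ccc(-c2coc3c(CC=C(C)C)c(OCOC)c(C[C@@H](O)C(C)=C)c(O)c3c2=O)c(OCOC)c1 | intermediate
33 | 3-(2,4-dihydroxyphenyl)-5,7-dihydroxy-6-[(2R)-2-hydroxy-3-methylbut-3-en-1-yl]-8-(3-methylbut-2-en-1-yl)-4H-chromen-4-one | C=C(C)[C@H](O)Cc1c(O)c(CC=C(C)C)c2occ(-c3ccc(O)cc3O)c(=O)c2c1O | target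

**Step count and risks**

Total: 18 steps. Longest linear sequence: 16 steps (steps 3 to 18, from 2,4-dimethoxyphenylacetic acid); the aryne branch (steps 1 and 2) joins at step 6.

Steps most likely to fail:

1. Step 6 (aryne cascade). The aryl anion may be protonated before acyl transfer, which stops the sequence at the aryl ester. Excess aryne may also arylate the phenoxide or the released methoxide, and the enol ether acid may degrade at 125 °C. The fallback is the deoxybenzoin route, which sets out from 1 and 6. Acylation of 3,5-dimethoxyphenol 1 with acid 6 in BF3·OEt2 at 85 °C (Friedel–Crafts acylation with Fries-type delivery ortho to the hydroxyl group) should give 2-(2,4-dimethoxyphenyl)-1-(2-hydroxy-4,6-dimethoxyphenyl)ethanone F1. Heating F1 with N,N-dimethylformamide dimethyl acetal in toluene at 100 °C adds the C2 carbon and closes the pyranone, returning to the route at 14.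

2. Step 17 (Claisen–Cope to C8). The Lewis acid may ionise the prenyl ether and strip the prenyl group, or the first shift may stall because it has to build a quaternary C6. The fallback sets out from 27 and puts the prenyl group on carbon directly. HCl in MeOH at room temperature removes the silyl and MOM groups together to give 3-(2,4-dihydroxyphenyl)-5,7-dihydroxy-6-[(2R)-2-hydroxy-3-methylbut-3-en-1-yl]-4H-chromen-4-one F2. Base-mediated nuclear prenylation of F2 with prenyl bromide 28 and NaOMe in MeOH at 0 °C should then alkylate C8, the only free carbon of the phloroglucinol ring. This classical C-alkylation is expected to be modest because O-prenyl ethers form as well, but after their separation it arrives directly at target 33.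

3. Step 14 (asymmetric epoxidation). Enantioselectivity may erode or turnover may be slow at the crowded olefin, and if the silyl ether is lost the freed phenol may bind titanium or open the epoxide. The fallback sets out from 21 and avoids titanium and the epoxy alcohol. Cross-metathesis of 21 with 2-methyl-2-butene (second-generation Grubbs catalyst (H2IMes)(PCy3)Cl2Ru=CHPh, CH2Cl2, 40 °C) gives 5-(tert-butyldimethylsilyloxy)-7,2',4'-tris(methoxymethoxy)-6-(3-methylbut-2-en-1-yl)isoflavone F3. Shi epoxidation of F3 with the D-fructose-derived ketone and Oxone (2KHSO5·KHSO4·K2SO4) in buffered MeCN–dimethoxymethane–water at 0 °C should give the (R)-epoxide 5-(tert-butyldimethylsilyloxy)-6-{[(2R)-3,3-dimethyloxiran-2-yl]methyl}-7,2',4'-tris(methoxymethoxy)isoflavone F4. Isomerisation of F4 with Al(OiPr)3 in toluene at 110 °C removes a methyl proton and opens the epoxide at the tertiary carbon, leaving the secondary C–O bond intact and returning to the route at 27.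

**Further compounds**

F1 | step 6 | 2-(2,4-dimethoxyphenyl)-1-(2-hydroxy-4,6-dimethoxyphenyl)ethanone | COc1ccc(CC(=O)c2c(O)cc(OC)cc2OC)c(OC)c1
F2 | step 17 | 3-(2,4-dihydroxyphenyl)-5,7-dihydroxy-6-[(2R)-2-hydroxy-3-methylbut-3-en-1-yl]-4H-chromen-4-one | C=C(C)[C@H](O)Cc1c(O)cc2occ(-c3ccc(O)cc3O)c(=O)c2c1O
F3 | step 14 | 5-(tert-butyldimethylsilyloxy)-7,2',4'-tris(methoxymethoxy)-6-(3-methylbut-2-en-1-yl)isoflavone | COCOc1ccc(-c2coc3cc(OCOC)c(CC=C(C)C)c(O[Si](C)(C)C(C)(C)C)c3c2=O)c(OCOC)c1
F4 | step 14 | 5-(tert-butyldimethylsilyloxy)-6-{[(2R)-3,3-dimethyloxiran-2-yl]methyl}-7,2',4'-tris(methoxymethoxy)isoflavone | COCOc1ccc(-c2coc3cc(OCOC)c(C[C@H]4OC4(C)C)c(O[Si](C)(C)C(C)(C)C)c3c2=O)c(OCOC)c1
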